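## Structural features

The target 27 is a monocyclic sesquiterpenoid: one eleven-membered carbocycle (humulane-type skeleton), numbered here C1 to C11, with no second ring to give it rigidity. C1 carries an exocyclic methylene group and its neighbour C11 a secondary hydroxyl, which together form a 2-methylene allylic alcohol. C4=C5 is a trisubstituted ring alkene with the free carboxyl group on C5 and E geometry, so the ring carbons C3 and C6 are cis and C3 is trans to the carboxyl group. C7 bears a 3-methylbutanoate ester and C9 a gem-dimethyl group. The two stereocentres, C7 (S) and C11 (S), are not adjacent: they stand 1,5 to each other with the quaternary C9 between them, so each needs its own source of asymmetry. Fragile points are the allylic alcohol beside a 1,1-disubstituted alkene (ionisation or transposition under acid), the acyloxy group γ to the acid carbonyl (lactonisation onto C7, acyl loss under base) and the enoate geometry. The real difficulty is to build the eleven-membered ring without a macrocyclisation, to fix the C4=C5 geometry, and to tell apart the two methylene neighbours of C11 (C1 and the neopentyl C10). The key step uses the fact that the C11 oxygen and the C4=C5 alkene are joined by the bridge C1–C2–C3, the δ,ε-unsaturated carbonyl pattern of an oxy-Cope product. Re-joining C5 to C11 and cutting C2–C3 folds the ring into a cycloheptane (C5–C6–C7–C8–C9–C10–C11) with a vinyl group on each of the adjacent carbons C5 and C11.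

## Logic of the disconnections

27 ⇒ 25. Only the alkyl–oxygen bond of the C5 carboxyl ester is cut. The acid has to be masked through every basic and hydridic step, and the tert-butyl ester also blocks lactonisation, resists the Grignard reagent and serves as the bulky group in the pericyclic transition state. No skeletal simplification results, but the last step carries no C–C or stereochemical burden. The forward step must spare the allylic alcohol, the exocyclic alkene and the C7 ester, hence a silyl triflate-mediated cleavage through 26 instead of protic acid.

25 ⇒ 24. The C11–H bond is cut, taking the carbinol back to the ketone. C11 has no neighbour that could relay chirality and its configuration is erased in the ring expansion, so a reagent-controlled reduction after all C–C bond formation is the clean source. One stereocentre disappears and C11 becomes the activating group for C1. The forward step needs 1,2-reduction from one face, with the C1 alkenyl arm read as the large group, and no hydroboration of the methylene group.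

24 ⇒ 20. The C1=CH2 bond is cut (through 23, 22 and 21). The reactive α-methylene ketone is best made directly before its reduction. The gain is a plain ketone. The forward step must enolise toward C1 and not toward C10 or either ester.

20 ⇒ 18 ⇒ 17. The acyl–oxygen bond at C7 is cut (acyl group from 19), then silicon is put back on oxygen. The C7 oxygen must travel as a silyl ether through enolate, Grignard and alkoxide chemistry, and it is acylated while it is the only free hydroxyl in the molecule, so the two hydroxyls of 27 never have to be differentiated. The forward desilylation must be non-basic so that the free C7 hydroxyl does not lactonise onto the C5 ester.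

17 ⇒ 14 and 15. C5–C11 is re-formed and C2–C3 is cut, the reverse of a [3,3] shift through 16. This trades the eleven-membered ring for a seven-membered one that already has the carboxyl on C5, the oxygen on C11 and both vinyl groups in place. The configuration of C5 and C11 relative to C7 becomes irrelevant. The forward step needs the two vinyl groups cis, a chair transition state with the ester equatorial, and a concerted pathway that outruns retro-aldol cleavage.

14 and 15 ⇒ 12 + 13. The C1–C11 bond between vinyl group and carbinol carbon is cut. The tertiary carbinol becomes a ketone and the cis-divinyl problem becomes one of facial selectivity. The forward addition must enter anti to the ester arm at C5 and must not enolise the ketone.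

12 ⇒ 9 + 10. The C4–C5 bond is cut; 10 serves as a vinyl cation equivalent through 11. The quaternary carbon reverts to the acidic carbon of a β-keto ester. The forward step needs C-alkylation at a hindered carbon and a clean thermal elimination.

9 ⇒ 8. The C5–C11 ring bond is cut (Dieckmann). The carbocycle becomes an open-chain diester whose two ester groups are chemically distinct. The forward closure must use the tert-butyl ester only as the enolate half and the methyl ester only as the acceptor, and must form a seven-membered ring.

8 ⇒ 7 ⇒ 6. The Si–O bond, then the C7–H bond are cut: the C7 stereocentre comes from a ketone. The γ-ester gives a hydrogenation catalyst a handle to distinguish two methylene flanks. The forward step must deliver hydrogen to one face, and the carbinol must be silylated before it can lactonise.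

6 ⇒ 2 + 3. The C6–C7 bond between acyl carbon and methylene is cut (through 4 and 5). Two small pieces result, each with its ester already in place. The forward acylation must leave both esters and the new ketone untouched.

2 ⇒ 1. One ester C–O bond is cut, leading back to a symmetrical cyclic anhydride. The forward opening needs no selectivity.

## Other disconnections considered

Alternative 1: The cut is at C7–C8 and C5–C6, and the ring stays open. In the forward direction the organolithium A2 would add to the vinylboronic ester A3. A palladium-catalysed conjunctive coupling with the (Z)-bromo enoate A4 under a chiral bisphosphine would then move C8 from boron to C7 while C6 couples to C5, giving the boronate A1.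
- In favour: three fragments of similar size are joined in one operation, and C7 is set by the catalyst in that same step, with the C–B bond oxidisable to C–O with retention. The C4=C5 geometry is carried over from A4 by a stereoretentive coupling, which is a firmer basis than a preference between two chair transition states; on this point the alternative is the better plan.
- Against: the key step closes no ring. The C1–C11 bond would still have to be made from the seco ynal A5 by a reductive alkyne–aldehyde macrocyclisation that must control ring size, alkyne regiochemistry and the C11 configuration at high dilution. The migrating carbon C8 is neopentyl, which slows the 1,2-shift relative to direct coupling.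
- Comparison: the alternative places its stereochemical load on one catalyst and one macrocyclisation; the chosen plan places it on a hydrogenation, a pericyclic transition state and a reduction, but needs no high-dilution step. The overall step count would be about equal, and the longest linear sequence of the alternative would be somewhat shorter.

Alternative 2: The cut is at C3–C4 of the fully functionalised ring. In the forward direction cathodic reduction of the redox-active ester A7 would release CO2 and a primary radical at C3. This would add 11-endo to C4 of the β-sulfonyl enoate and expel a sulfonyl radical to give the protected target A6.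
- In favour: the ring is closed on material that already holds both stereocentres, the methylene group and the C7 ester, so only two deprotections would remain; the endgame is better than in the chosen plan. The conditions are base-free, so C7 can carry its ester throughout, where the chosen plan must keep it silylated.
- Against: the ring is closed end to end by a short-lived primary radical that can instead be reduced further, abstract hydrogen or dimerise. The C4=C5 geometry would be decided in the β-scission of a mobile α-ester radical and is not stereospecific. A7 is a long linear precursor in which C7 and C11 must be set independently.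
- Comparison: the reacting carbons are chain termini here, but vinyl termini on adjacent ring atoms in the chosen plan. The two plans are equal in needing two separate asymmetric steps. The alternative is shorter after ring closure but longer and less convergent before it.

Alternative 3: The cut is at C5–C11, the same bond the chosen plan breaks, but within the fused six–seven epoxy ketone A9. In the forward direction an arenesulfonyl hydrazone of the C4 ketone would fragment with loss of N2 and sulfinate to give the ynone A8.
- In favour: the ring is again made by expansion and not by end-to-end closure, equal to the chosen plan on the central point. The fragmentation has no alkoxide and no retro-aldol escape, so the key step itself is probably the more reliable of the two. A8 carries the same C11 ketone, so the C1/C11 endgame would be shared.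
- Against: A8 has a triple bond where the target has a carboxylated alkene. The carboxyl carbon would have to be added at C5 and not C4 of an alkyne whose two ends differ only through the C7 oxygen one carbon away, although syn addition would give the right in-ring geometry automatically. Epoxidation of a tetrasubstituted enone is slow.
- Comparison: the chosen plan installs the carboxyl before expansion and takes the geometry from the transition state. The alternative trades that for a sturdier fragmentation at the cost of a regiochemical problem and a few more steps.

Key step: step 8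

Remark: positions are cited with the ring numbering of 27 (C1 to C11) in every intermediate, and ring compounds 16 to 27 are named with it. The cycloheptanol is carried as the pair 14/15 because its C5/C11 configuration relative to C7 vanishes in step 8.

## Route

Step 1
Reactants: 1 3,3-dimethylglutaric anhydride
Product: 2 5-methoxy-3,3-dimethyl-5-oxopentanoic acid
Conditions: MeOH, reflux
Reagents that add atoms: methanol, CO
Why: Alcoholysis of a symmetrical cyclic anhydride; both carbonyl groups are equivalent, so one half ester results and the future C7 and C11 termini become distinguishable.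

Step 2
Reactants: 2 5-methoxy-3,3-dimethyl-5-oxopentanoic acid; 3 tert-butyl 3-bromopropanoate
Product: 6 8-tert-butyl 1-methyl 3,3-dimethyl-5-oxooctanedioate, via acid chloride 4 (not isolated), via zinc homoenolate 5 (not isolated)
Conditions: 2, (COCl)2, DMF (cat.), CH2Cl2, 0 °C to rt, evaporate; 3, Zn dust (activated), LiCl, THF, 50 °C; combine, Pd(PPh3)4 (3 mol %), THF, 0 °C to rt
Reagents that add atoms: none
Why: Negishi acylation: zerovalent palladium inserts into the acyl chloride, the ester-stabilised alkylzinc transmetalates and reductive elimination forms the C6–C7 bond; the zinc reagent adds neither to the esters nor to the product ketone.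

Step 3
Reactants: 6 8-tert-butyl 1-methyl 3,3-dimethyl-5-oxooctanedioate
Product: 7 8-tert-butyl 1-methyl (5R)-5-hydroxy-3,3-dimethyloctanedioate
Conditions: H2 (50 atm), RuCl2[(S)-BINAP] (1 mol %), MeOH, 30 °C; crude product taken directly into step 4
Reagents that add atoms: none
Why: Noyori hydrogenation of a γ-keto ester: the tert-butyl ester carbonyl and the ketone bind divalent ruthenium together, so the catalyst distinguishes the ester arm from the other methylene arm; the (S)-BINAP complex should, by analogy with 4-oxo esters giving (S)-lactones, deliver hydrogen to the face that gives the required carbinol, named (5R) here because the gem-dimethyl arm outranks the ester arm.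

Step 4
Reactants: 7 8-tert-butyl 1-methyl (5R)-5-hydroxy-3,3-dimethyloctanedioate
Product: 8 8-tert-butyl 1-methyl (5R)-5-[(tert-butyldimethylsilyl)oxy]-3,3-dimethyloctanedioate
Conditions: TBSCl, imidazole, DMF, 0 °C to rt
Reagents that add atoms: tert-butyldimethylsilyl chloride, CC(C)(C)[Si](C)(C)Cl
Why: Imidazole-promoted silylation of a secondary alcohol, run at once so that the carbinol cannot close a δ-lactone onto the methyl ester; the silyl ether tolerates the enolate, Grignard and alkoxide steps ahead.

Step 5
Reactants: 8 8-tert-butyl 1-methyl (5R)-5-[(tert-butyldimethylsilyl)oxy]-3,3-dimethyloctanedioate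
Product: 9 tert-butyl (6R)-6-[(tert-butyldimethylsilyl)oxy]-4,4-dimethyl-2-oxocycloheptane-1-carboxylate
Conditions: KOtBu (1.5 equiv), THF (0.02 M), 0 °C to rt; AcOH
Reagents that add atoms: none
Why: Dieckmann condensation: the tert-butyl ester can serve only as enolate partner and the methyl ester as acyl acceptor (the other mode needs attack of the neopentyl C10 enolate on a tert-butyl ester); seven-membered closure is helped by the gem-dimethyl group (Thorpe–Ingold effect) and driven by deprotonation of the β-keto ester formed.

Step 6
Reactants: 9 tert-butyl (6R)-6-[(tert-butyldimethylsilyl)oxy]-4,4-dimethyl-2-oxocycloheptane-1-carboxylate; 10 phenyl vinyl sulfoxide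
Product: 12 tert-butyl (6S)-6-[(tert-butyldimethylsilyl)oxy]-1-ethenyl-4,4-dimethyl-2-oxocycloheptane-1-carboxylate, via sulfoxide adduct 11 (not isolated)
Conditions: KOtBu (0.2 equiv), tBuOH–THF, rt to 50 °C; work-up; xylenes, CaCO3, 140 °C
Reagents that add atoms: none
Why: Michael addition of the β-keto ester enolate to the vinyl sulfoxide (a vinyl cation equivalent) under catalytic base, then sulfoxide pyrolysis; the syn-elimination can take hydrogen only from the carbon attached to C5, so only the vinyl group on the quaternary carbon can form, and C5 arises as both epimers, which does not matter.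

Step 7
Reactants: 12 tert-butyl (6S)-6-[(tert-butyldimethylsilyl)oxy]-1-ethenyl-4,4-dimethyl-2-oxocycloheptane-1-carboxylate; 13 vinylmagnesium bromide
Product: 14 tert-butyl (1S,2R,6S)-6-[(tert-butyldimethylsilyl)oxy]-1,2-diethenyl-2-hydroxy-4,4-dimethylcycloheptane-1-carboxylate together with 15 tert-butyl (1R,2S,6S)-6-[(tert-butyldimethylsilyl)oxy]-1,2-diethenyl-2-hydroxy-4,4-dimethylcycloheptane-1-carboxylate (both cis-divinyl)
Conditions: 13 (1.5 equiv), THF, −78 °C; sat. aq NH4Cl at −78 °C
Reagents that add atoms: none
Why: Grignard 1,2-addition to the ketone (the tert-butyl ester is too hindered to compete); in the donor solvent at −78 °C the addition should follow a non-chelated Felkin–Anh array with the bulky, electron-withdrawing ester arm perpendicular to the carbonyl plane, so the vinyl group enters anti to the ester and therefore cis to the C5 vinyl group, each C5 epimer of 12 giving its own cis-divinyl carbinol.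

Step 8
Reactants: 14 tert-butyl (1S,2R,6S)-6-[(tert-butyldimethylsilyl)oxy]-1,2-diethenyl-2-hydroxy-4,4-dimethylcycloheptane-1-carboxylate; 15 its (1R,2S,6S) diastereomer
Product: 17 tert-butyl (4E,7S)-7-[(tert-butyldimethylsilyl)oxy]-9,9-dimethyl-11-oxocycloundec-4-ene-5-carboxylate, via potassium enolate 16 (not isolated)
Conditions: KN(SiMe3)2 (1.1 equiv), 18-crown-6 (1.2 equiv), THF, −78 to −20 °C; AcOH, −78 °C
Reagents that add atoms: none
Why: Deprotonation gives the crown-separated potassium alkoxide, whose oxyanion weakens the adjacent C5–C11 bond; a concerted [3,3] shift through the chair array C2–C1–C11–C5–C4–C3 then forms C2–C3 as C5–C11 breaks (anionic oxy-Cope rearrangement, closest precedent the four-carbon ring expansion of 1,2-divinylcycloalkanols to medium-ring enones). The eleven-membered ring is closed by ring expansion and not end to end: the bonding carbons C2 and C3 are vinyl termini held on adjacent ring atoms, so the seven-membered ring grows by four atoms without a macrocyclisation. No stereocentre is created; C5 and C11 become trigonal, which is why 14 and 15 converge, and C7 is untouched. The selectivity needed is the C4=C5 geometry: with the vinyl groups cis, one ring bond must be axial and one equatorial, and the chair with the tert-butyl ester equatorial and C6 axial on C5 (C10 equatorial, oxyanion axial on C11) places C3 cis to C6 and trans to the ester. The other chair would need an axial ester and an in-ring trans trisubstituted alkene, and a boat gives the same C4=C5 geometry as the favoured chair. The shift delivers the enolate 16 with its double bond at C1=C11, and protonation at −78 °C gives the ketone before excess base can deconjugate the enoate. The competing process is retro-aldol cleavage to an ester dienolate and a vinyl ketone; one equivalent of soluble base, the ion-pair-free alkoxide and low temperature favour the pericyclic path.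

Step 9
Reactants: 17 tert-butyl (4E,7S)-7-[(tert-butyldimethylsilyl)oxy]-9,9-dimethyl-11-oxocycloundec-4-ene-5-carboxylate
Product: 18 tert-butyl (4E,7S)-7-hydroxy-9,9-dimethyl-11-oxocycloundec-4-ene-5-carboxylate
Conditions: HF·pyridine, pyridine, THF, 0 °C to rt
Reagents that add atoms: none
Why: Fluoride cleavage of the silyl ether under buffered, non-basic conditions: no alkoxide forms, so the freed C7 hydroxyl does not lactonise onto the C5 tert-butyl ester; any transannular hemiketal with C11 stays in equilibrium with the open form.

Step 10
Reactants: 18 tert-butyl (4E,7S)-7-hydroxy-9,9-dimethyl-11-oxocycloundec-4-ene-5-carboxylate; 19 isovaleric anhydride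
Product: 20 tert-butyl (4E,7S)-9,9-dimethyl-7-[(3-methylbutanoyl)oxy]-11-oxocycloundec-4-ene-5-carboxylate
Conditions: 19 (1.5 equiv), DMAP (0.1 equiv), pyridine, CH2Cl2, 0 °C to rt
Reagents that add atoms: none
Why: DMAP-catalysed acylation of the only free hydroxyl with retention at C7; doing it before the C11 hydroxyl exists removes any need to differentiate two alcohols.

Step 11
Reactants: 20 tert-butyl (4E,7S)-9,9-dimethyl-7-[(3-methylbutanoyl)oxy]-11-oxocycloundec-4-ene-5-carboxylate
Product: 24 tert-butyl (4E,7S)-9,9-dimethyl-1-methylidene-7-[(3-methylbutanoyl)oxy]-11-oxocycloundec-4-ene-5-carboxylate, via lithium enolate 21 (not isolated), via Mannich base 22 (not isolated), via ammonium iodide 23 (not isolated)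
Conditions: LiN(SiMe3)2 (1.05 equiv), THF, −78 °C; Me2N=CH2 iodide (Eschenmoser's salt), −78 to 0 °C; MeI, CH2Cl2, rt; aq NaHCO3, CH2Cl2, rt
Reagents that add atoms: N,N-dimethylmethyleneiminium iodide (Eschenmoser's salt), C=[N+](C)C.[I-]
Why: Kinetic deprotonation by the hindered amide at −78 °C should take the C1 hydrogens and not the neopentyl C10 hydrogens, and the ketone before the less acidic esters; Mannich reaction of the enolate, exhaustive methylation and base-induced β-elimination then give the exocyclic enone, which is used at once.

Step 12
Reactants: 24 tert-butyl (4E,7S)-9,9-dimethyl-1-methylidene-7-[(3-methylbutanoyl)oxy]-11-oxocycloundec-4-ene-5-carboxylate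
Product: 25 tert-butyl (4E,7S,11S)-11-hydroxy-9,9-dimethyl-1-methylidene-7-[(3-methylbutanoyl)oxy]cycloundec-4-ene-5-carboxylate
Conditions: (R)-2-methyl-CBS-oxazaborolidine (0.5 equiv), catecholborane (1.5 equiv), toluene, −78 °C; MeOH, then aqueous work-up
Reagents that add atoms: none
Why: Corey–Bakshi–Shibata reduction: the ketone binds the catalyst boron through the lone pair anti to the α-branched alkenyl arm (C1), which takes the large position, and the (R)-catalyst then delivers hydride to the face that gives the (11S) carbinol; catecholborane at −78 °C avoids hydroboration of the methylene group and reduction of the enoate.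

Step 13
Reactants: 25 tert-butyl (4E,7S,11S)-11-hydroxy-9,9-dimethyl-1-methylidene-7-[(3-methylbutanoyl)oxy]cycloundec-4-ene-5-carboxylate
Product: 27 (4E,7S,11S)-11-hydroxy-9,9-dimethyl-1-methylidene-7-[(3-methylbutanoyl)oxy]cycloundec-4-ene-5-carboxylic acid, via bis(trimethylsilyl) derivative 26 (not isolated)
Conditions: TMSOTf (3 equiv), 2,6-lutidine (4 equiv), CH2Cl2, 0 °C to rt; aq citric acid, MeOH, rt
Reagents that add atoms: none
Why: Trimethylsilyl triflate with 2,6-lutidine converts the tert-butyl ester into a silyl ester with loss of 2-methylpropene under buffered, aprotic conditions that spare the allylic C11 oxygen (silylated in passing), the exocyclic alkene and the C7 ester; mild aqueous acid then removes both silyl groups without touching either stereocentre.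

## Compound list

1 | 3,3-dimethylglutaric anhydride (4,4-dimethyloxane-2,6-dione) | CC1(C)CC(=O)OC(=O)C1 | starting material
2 | 5-methoxy-3,3-dimethyl-5-oxopentanoic acid | COC(=O)CC(C)(C)CC(=O)O | intermediate
3 | tert-butyl 3-bromopropanoate | CC(C)(C)OC(=O)CCBr | starting material
4 | methyl 5-chloro-3,3-dimethyl-5-oxopentanoate (acid chloride, not isolated) | COC(=O)CC(C)(C)CC(=O)Cl | intermediate
5 | (3-tert-butoxy-3-oxopropyl)zinc bromide (zinc homoenolate, not isolated) | CC(C)(C)OC(=O)CC[Zn]Br | intermediate
6 | 8-tert-butyl 1-methyl 3,3-dimethyl-5-oxooctanedioate | COC(=O)CC(C)(C)CC(=O)CCC(=O)OC(C)(C)C | intermediate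
7 | 8-tert-butyl 1-methyl (5R)-5-hydroxy-3,3-dimethyloctanedioate | COC(=O)CC(C)(C)C[C@H](O)CCC(=O)OC(C)(C)C | intermediate
8 | 8-tert-butyl 1-methyl (5R)-5-[(tert-butyldimethylsilyl)oxy]-3,3-dimethyloctanedioate | COC(=O)CC(C)(C)C[C@H](O[Si](C)(C)C(C)(C)C)CCC(=O)OC(C)(C)C | intermediate
9 | tert-butyl (6R)-6-[(tert-butyldimethylsilyl)oxy]-4,4-dimethyl-2-oxocycloheptane-1-carboxylate (C1 epimers and enol form) | CC(C)(C)OC(=O)C1C[C@@H](O[Si](C)(C)C(C)(C)C)CC(C)(C)CC1=O | intermediate
10 | phenyl vinyl sulfoxide | C=CS(=O)c1ccccc1 | starting material
11 | tert-butyl (6S)-6-[(tert-butyldimethylsilyl)oxy]-4,4-dimethyl-2-oxo-1-[2-(phenylsulfinyl)ethyl]cycloheptane-1-carboxylate (sulfoxide adduct, mixture at C1 and sulfur, not isolated) | CC(C)(C)OC(=O)C1(CCS(=O)c2ccccc2)C[C@@H](O[Si](C)(C)C(C)(C)C)CC(C)(C)CC1=O | intermediate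
12 | tert-butyl (6S)-6-[(tert-butyldimethylsilyl)oxy]-1-ethenyl-4,4-dimethyl-2-oxocycloheptane-1-carboxylate (both C1 epimers) | C=CC1(C(=O)OC(C)(C)C)C[C@@H](O[Si](C)(C)C(C)(C)C)CC(C)(C)CC1=O | intermediate
13 | vinylmagnesium bromide | C=C[Mg]Br | starting material
14 | tert-butyl (1S,2R,6S)-6-[(tert-butyldimethylsilyl)oxy]-1,2-diethenyl-2-hydroxy-4,4-dimethylcycloheptane-1-carboxylate (vinyl groups cis) | C=C[C@]1(O)CC(C)(C)C[C@H](O[Si](C)(C)C(C)(C)C)C[C@@]1(C=C)C(=O)OC(C)(C)C | intermediate
15 | tert-butyl (1R,2S,6S)-6-[(tert-butyldimethylsilyl)oxy]-1,2-diethenyl-2-hydroxy-4,4-dimethylcycloheptane-1-carboxylate (vinyl groups cis) | C=C[C@@]1(O)CC(C)(C)C[C@H](O[Si](C)(C)C(C)(C)C)C[C@]1(C=C)C(=O)OC(C)(C)C | intermediate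
16 | potassium enolate of 17 with the C1=C11 double bond (C10 trans to C2, not isolated) | [K+].[O-]/C1=C\CC/C=C(/C(=O)OC(C)(C)C)C[C@@H](O[Si](C)(C)C(C)(C)C)CC(C)(C)C1 | intermediate
17 | tert-butyl (4E,7S)-7-[(tert-butyldimethylsilyl)oxy]-9,9-dimethyl-11-oxocycloundec-4-ene-5-carboxylate | O=C1CCC/C=C(/C(=O)OC(C)(C)C)C[C@@H](O[Si](C)(C)C(C)(C)C)CC(C)(C)C1 | intermediate
18 | tert-butyl (4E,7S)-7-hydroxy-9,9-dimethyl-11-oxocycloundec-4-ene-5-carboxylate | O=C1CCC/C=C(/C(=O)OC(C)(C)C)C[C@@H](O)CC(C)(C)C1 | intermediate
19 | isovaleric anhydride (3-methylbutanoic anhydride) | CC(C)CC(=O)OC(=O)CC(C)C | starting material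
20 | tert-butyl (4E,7S)-9,9-dimethyl-7-[(3-methylbutanoyl)oxy]-11-oxocycloundec-4-ene-5-carboxylate | O=C1CCC/C=C(/C(=O)OC(C)(C)C)C[C@@H](OC(=O)CC(C)C)CC(C)(C)C1 | intermediate
21 | lithium enolate of 20 with the C1=C11 double bond (not isolated) | [Li+].[O-]C1=CCC/C=C(/C(=O)OC(C)(C)C)C[C@@H](OC(=O)CC(C)C)CC(C)(C)C1 | intermediate
22 | tert-butyl (4E,7S)-1-[(dimethylamino)methyl]-9,9-dimethyl-7-[(3-methylbutanoyl)oxy]-11-oxocycloundec-4-ene-5-carboxylate (Mannich base, C1 epimers, not isolated) | CN(C)CC1CC/C=C(/C(=O)OC(C)(C)C)C[C@@H](OC(=O)CC(C)C)CC(C)(C)CC1=O | intermediate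
23 | trimethylammonium iodide of 22 (not isolated) | C[N+](C)(C)CC1CC/C=C(/C(=O)OC(C)(C)C)C[C@@H](OC(=O)CC(C)C)CC(C)(C)CC1=O.[I-] | intermediate
24 | tert-butyl (4E,7S)-9,9-dimethyl-1-methylidene-7-[(3-methylbutanoyl)oxy]-11-oxocycloundec-4-ene-5-carboxylate | C=C1CC/C=C(/C(=O)OC(C)(C)C)C[C@@H](OC(=O)CC(C)C)CC(C)(C)CC1=O | intermediate
25 | tert-butyl (4E,7S,11S)-11-hydroxy-9,9-dimethyl-1-methylidene-7-[(3-methylbutanoyl)oxy]cycloundec-4-ene-5-carboxylate | C=C1CC/C=C(/C(=O)OC(C)(C)C)C[C@@H](OC(=O)CC(C)C)CC(C)(C)C[C@@H]1O | intermediate
26 | trimethylsilyl (4E,7S,11S)-9,9-dimethyl-1-methylidene-7-[(3-methylbutanoyl)oxy]-11-[(trimethylsilyl)oxy]cycloundec-4-ene-5-carboxylate (not isolated) | C=C1CC/C=C(/C(=O)O[Si](C)(C)C)C[C@@H](OC(=O)CC(C)C)CC(C)(C)C[C@@H]1O[Si](C)(C)C | intermediate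
27 | (4E,7S,11S)-11-hydroxy-9,9-dimethyl-1-methylidene-7-[(3-methylbutanoyl)oxy]cycloundec-4-ene-5-carboxylic acid (CNP0400752.1) | C=C1CC/C=C(/C(=O)O)C[C@@H](OC(=O)CC(C)C)CC(C)(C)C[C@@H]1O | target

## Step count and least certain steps

Total: 13 steps. Longest linear sequence: 13 steps (1 to 27); 3, 10, 13 and 19 enter as purchased reagents.

Step 8 (key step). The most likely failure is fragmentation of the alkoxide by retro-aldol cleavage of C5–C11, because the ester-stabilised dienolate is a good leaving group. Re-closure by conjugate addition would then lose control of the C4=C5 geometry or give a two-carbon ring expansion, and excess base could deconjugate the enoate. Fallback: a neutral siloxy-Cope rearrangement, setting out from 14 and 15 and returning at 17. N-(Trimethylsilyl)imidazole would convert them into trimethylsilyl ether F1 and trimethylsilyl ether F2. Heating in degassed mesitylene (sealed, base-washed glass, about 180 °C) should then give silyl enol ether F3 through the same chair, with no alkoxide present to fragment. Aqueous citric acid in THF would hydrolyse F3 to 17.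

Step 7. The most likely failure is poor facial selectivity. If a magnesium chelate between ketone and ester becomes the reacting form, attack anti to the C5 vinyl group would favour the trans-divinyl carbinols, which rearrange through a chair to the wrong C4=C5 geometry. Enolisation of the hindered ketone is a second risk. Fallback: deliver the two carbons as an alkyne, setting out from 12 and returning at 14 and 15. Ethynylmagnesium bromide with anhydrous CeCl3 in THF at −78 °C should give ethynyl carbinol F4 and ethynyl carbinol F5. The rod-like nucleophile is less affected by the C9 methyl groups and should follow the stereoelectronic preference anti to the ester, and CeCl3 suppresses enolisation. Semihydrogenation (H2, Pd/CaCO3 poisoned with Pb(OAc)2, quinoline) would then give 14 and 15.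

Step 12. The most likely failure is poor facial selectivity, since the neopentyl-type C10 arm is not small and the ring conformation imposed by C7 may oppose the catalyst; conjugate reduction is a lesser risk. Fallback: substrate-independent reduction with recycling, setting out from 24 and returning at 25. Luche reduction (NaBH4, CeCl3·7H2O, MeOH, −78 °C) would give 25 together with its C11 epimer F6. The two are diastereomers and separable by chromatography, and F6 would be re-oxidised to 24 with MnO2 in CH2Cl2 and reduced again.

Step 11. The most likely failure is loss of regiocontrol in the enolisation (C10 instead of C1), proton abstraction next to the isovalerate carbonyl or at C3 of the enoate, or acyl transfer to the enolate. Fallback: let the rearrangement fix the regiochemistry, setting out from 14 and 15 and returning at 24.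
- The conditions of step 8 are used, but enolate 16 is quenched at −78 °C with Eschenmoser's salt instead of acid, giving Mannich base F7.
- Methyl iodide converts F7 into ammonium iodide F8, and aqueous NaHCO3 eliminates it to silyloxy enone F9.
- HF·pyridine then gives hydroxy enone F10, and acylation with 19 and DMAP gives 24.

Step 3. The most likely failure is insufficient enantioface discrimination: both ketone neighbours are methylene groups, the δ-ester can compete for divalent ruthenium, and the sense of induction rests on analogy. Lactonisation of the carbinol onto the methyl ester before silylation is a second risk. Fallback: create C7 by forming the C6–C7 bond under catalyst control, setting out from 2 and returning at 7.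
- BH3·SMe2 reduces the acid of 2 to hydroxy ester F11, and TEMPO with PhI(OAc)2 oxidises it to aldehyde F12.
- Zinc-mediated asymmetric addition of tert-butyl propiolate (Me2Zn, ProPhenol ligand of the enantiomer that gives the (5S) carbinol) gives propargylic alcohol F13.
- Hydrogenation (H2, Pd/C, EtOAc) saturates the triple bond to give 7.

Step 6. The most likely failure is sluggish or reversible conjugate addition at the hindered, fully substituted enolate carbon, together with side reactions of benzenesulfenic acid during the pyrolysis. Fallback: electrophilic alkynylation, setting out from 9 and returning at 12. 1-[(Trimethylsilyl)ethynyl]-1,2-benziodoxol-3(1H)-one with TBAF in THF at −78 °C should transfer an ethynyl group to the β-keto ester carbon to give ethynyl keto ester F14. Semihydrogenation (H2, Pd/CaCO3 poisoned with Pb(OAc)2, quinoline) would then give 12.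

## Further compounds

F1 | step 8 | tert-butyl (1S,2R,6S)-6-[(tert-butyldimethylsilyl)oxy]-1,2-diethenyl-4,4-dimethyl-2-[(trimethylsilyl)oxy]cycloheptane-1-carboxylate | C=C[C@]1(O[Si](C)(C)C)CC(C)(C)C[C@H](O[Si](C)(C)C(C)(C)C)C[C@@]1(C=C)C(=O)OC(C)(C)C
F2 | step 8 | tert-butyl (1R,2S,6S)-6-[(tert-butyldimethylsilyl)oxy]-1,2-diethenyl-4,4-dimethyl-2-[(trimethylsilyl)oxy]cycloheptane-1-carboxylate | C=C[C@@]1(O[Si](C)(C)C)CC(C)(C)C[C@H](O[Si](C)(C)C(C)(C)C)C[C@]1(C=C)C(=O)OC(C)(C)C
F3 | step 8 | tert-butyl (4E,7S)-7-[(tert-butyldimethylsilyl)oxy]-9,9-dimethyl-11-[(trimethylsilyl)oxy]cycloundeca-1(11),4-diene-5-carboxylate | C[Si](C)(C)OC1=CCC/C=C(/C(=O)OC(C)(C)C)C[C@@H](O[Si](C)(C)C(C)(C)C)CC(C)(C)C1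
F4 | step 7 | tert-butyl (1S,2R,6S)-6-[(tert-butyldimethylsilyl)oxy]-1-ethenyl-2-ethynyl-2-hydroxy-4,4-dimethylcycloheptane-1-carboxylate | C#C[C@]1(O)CC(C)(C)C[C@H](O[Si](C)(C)C(C)(C)C)C[C@@]1(C=C)C(=O)OC(C)(C)C
F5 | step 7 | tert-butyl (1R,2S,6S)-6-[(tert-butyldimethylsilyl)oxy]-1-ethenyl-2-ethynyl-2-hydroxy-4,4-dimethylcycloheptane-1-carboxylate | C#C[C@@]1(O)CC(C)(C)C[C@H](O[Si](C)(C)C(C)(C)C)C[C@]1(C=C)C(=O)OC(C)(C)C
F6 | step 12 | tert-butyl (4E,7S,11R)-11-hydroxy-9,9-dimethyl-1-methylidene-7-[(3-methylbutanoyl)oxy]cycloundec-4-ene-5-carboxylate | C=C1CC/C=C(/C(=O)OC(C)(C)C)C[C@@H](OC(=O)CC(C)C)CC(C)(C)C[C@H]1O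
F7 | step 11 | tert-butyl (4E,7S)-7-[(tert-butyldimethylsilyl)oxy]-1-[(dimethylamino)methyl]-9,9-dimethyl-11-oxocycloundec-4-ene-5-carboxylate | CN(C)CC1CC/C=C(/C(=O)OC(C)(C)C)C[C@@H](O[Si](C)(C)C(C)(C)C)CC(C)(C)CC1=O
F8 | step 11 | trimethylammonium iodide of F7 | C[N+](C)(C)CC1CC/C=C(/C(=O)OC(C)(C)C)C[C@@H](O[Si](C)(C)C(C)(C)C)CC(C)(C)CC1=O.[I-]
F9 | step 11 | tert-butyl (4E,7S)-7-[(tert-butyldimethylsilyl)oxy]-9,9-dimethyl-1-methylidene-11-oxocycloundec-4-ene-5-carboxylate | C=C1CC/C=C(/C(=O)OC(C)(C)C)C[C@@H](O[Si](C)(C)C(C)(C)C)CC(C)(C)CC1=O
F10 | step 11 | tert-butyl (4E,7S)-7-hydroxy-9,9-dimethyl-1-methylidene-11-oxocycloundec-4-ene-5-carboxylate | C=C1CC/C=C(/C(=O)OC(C)(C)C)C[C@@H](O)CC(C)(C)CC1=O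
F11 | step 3 | methyl 5-hydroxy-3,3-dimethylpentanoate | COC(=O)CC(C)(C)CCO
F12 | step 3 | methyl 3,3-dimethyl-5-oxopentanoate | COC(=O)CC(C)(C)CC=O
F13 | step 3 | 8-tert-butyl 1-methyl (5S)-5-hydroxy-3,3-dimethyloct-6-ynedioate | COC(=O)CC(C)(C)C[C@H](O)C#CC(=O)OC(C)(C)C
F14 | step 6 | tert-butyl (6S)-6-[(tert-butyldimethylsilyl)oxy]-1-ethynyl-4,4-dimethyl-2-oxocycloheptane-1-carboxylate | C#CC1(C(=O)OC(C)(C)C)C[C@@H](O[Si](C)(C)C(C)(C)C)CC(C)(C)CC1=O
A1 | alternative 1 | tert-butyl (2E)-2-{(2S)-6-[(tert-butyldimethylsilyl)oxy]-4,4-dimethyl-2-(4,4,5,5-tetramethyl-1,3,2-dioxaborolan-2-yl)hexyl}-7-(trimethylsilyl)hept-2-en-6-ynoate | CC(C)(C)[Si](C)(C)OCCC(C)(C)C[C@H](B1OC(C)(C)C(C)(C)O1)C/C(C(=O)OC(C)(C)C)=C\CCC#C[Si](C)(C)C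
A2 | alternative 1 | {4-[(tert-butyldimethylsilyl)oxy]-2,2-dimethylbutyl}lithium | [Li]CC(C)(C)CCO[Si](C)(C)C(C)(C)C
A3 | alternative 1 | vinylboronic acid pinacol ester | C=CB1OC(C)(C)C(C)(C)O1
A4 | alternative 1 | tert-butyl (2Z)-2-bromo-7-(trimethylsilyl)hept-2-en-6-ynoate | CC(C)(C)OC(=O)/C(Br)=C/CCC#C[Si](C)(C)C
A5 | alternative 1 | tert-butyl (2E)-2-{(2S)-4,4-dimethyl-2-[(3-methylbutanoyl)oxy]-6-oxohexyl}hept-2-en-6-ynoate | O=CCC(C)(C)C[C@H](OC(=O)CC(C)C)C/C(C(=O)OC(C)(C)C)=C\CCC#C
A6 | alternative 2 | tert-butyl (4E,7S,11S)-11-[(tert-butyldimethylsilyl)oxy]-9,9-dimethyl-1-methylidene-7-[(3-methylbutanoyl)oxy]cycloundec-4-ene-5-carboxylate | C=C1CC/C=C(/C(=O)OC(C)(C)C)C[C@@H](OC(=O)CC(C)C)CC(C)(C)C[C@@H]1O[Si](C)(C)C(C)(C)C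
A7 | alternative 2 | 1,3-dioxoisoindolin-2-yl (5S,9S,11E)-11-(tert-butoxycarbonyl)-5-[(tert-butyldimethylsilyl)oxy]-7,7-dimethyl-4-methylidene-9-[(3-methylbutanoyl)oxy]-12-(phenylsulfonyl)dodec-11-enoate | O=C(CCC(=C)[C@@H](O[Si](C)(C)C(C)(C)C)CC(C)(C)C[C@H](OC(=O)CC(C)C)C/C(C(=O)OC(C)(C)C)=C\S(=O)(=O)c1ccccc1)ON1C(=O)c2ccccc2C1=O
A8 | alternative 3 | (7S)-7-[(tert-butyldimethylsilyl)oxy]-9,9-dimethylcycloundec-4-yn-11-one (target numbering) | O=C1CCCC#CC[C@@H](O[Si](C)(C)C(C)(C)C)CC(C)(C)C1
A9 | alternative 3 | fused six–seven epoxy ketone: 5-[(tert-butyldimethylsilyl)oxy]-3,3-dimethyl-1,7-epoxybicyclo[5.4.0]undecan-8-one, silyloxy carbon configured as C7 of the target | O=C1CCCC2(O3)CC(C)(C)C[C@H](O[Si](C)(C)C(C)(C)C)CC123
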